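The plan rests on cutting the oxepane between C5 and C6: the ring segment C5H2–C6(=C1'H–C2'H2OAc)–C7H2–O1 is the cis-1,4-hydro-oxygenation product of a C5=C6–C1'=C2' diene. Ring-closing enyne metathesis builds that 6-vinyl-2,3,4,7-tetrahydrooxepine in one operation, forming the C5–C6 bond, the seven-membered ring and the vinyl group together; nickel-catalysed 1,4-hydroboration then fixes the exocyclic alkene geometry. The metathesis precursor is acyclic: the tertiary oxygen O1 on C2 carries a propargyl group (C7, C6, C1'), C3 carries an acetate and an allyl group (C4, C5), and the C5'' hydroxyl is a silyl ether. C2 and C3 come from a Sharpless epoxide opened by propargyl alcohol.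

Key step: step 13

Remark: locants are O1, C2 (CH3, side chain), C3 (OAc), C4, C5, C6, C7 in the ring, C1'/C2' in the exocyclic chain and C1''–C8'' in the side chain counted from C2; aldehyde 2 is assumed to be used at once as a crude solution because its double bond migrates easily.

Abbreviations: TBS = tert-butyldimethylsilyl; Ipc = isopinocampheyl derived from (+)-α-pinene; Bpin = pinacolboryl; 9-BBN = 9-borabicyclo[3.3.1]nonane.

**Route**

Step 1
Reactants: 1 4-methylpent-3-en-1-ol
Product: 2 4-methylpent-3-enal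
Conditions: Dess–Martin periodinane, pyridine, CH2Cl2, 0 °C; filtered and used at once
Reagents that add atoms: none
Why: Dess–Martin oxidation of a primary alcohol stops at the aldehyde under buffered, near-neutral conditions, which keeps the β,γ-double bond from moving into conjugation; no stereocentre is involved.

Step 2
Reactants: 2 4-methylpent-3-enal; 3 cis-but-2-ene
Product: 8 (3R,4R)-3,7-dimethylocta-1,6-dien-4-ol, via crotylpotassium 4 (not isolated), via borate complex 5 (not isolated), via crotylborane 6 (not isolated), via borinate ester 7 (not isolated)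
Conditions: 3, KOtBu, n-BuLi, THF, −78 → −45 °C; (−)-Ipc2BOMe, −78 °C; BF3·OEt2, −78 °C; 2, −78 °C; NaOH, H2O2, rt
Reagents that add atoms: potassium tert-butoxide, CC(C)(C)[O-].[K+] (potassium of 4 and 5 only); (−)-B-methoxydiisopinocampheylborane, COB([C@@H]1C[C@@H]2C[C@H]([C@H]1C)C2(C)C)[C@@H]1C[C@@H]2C[C@H]([C@H]1C)C2(C)C (boron unit of 5, 6 and 7 only; nothing of it remains in 8)
Why: Brown crotylboration: the (Z)-crotylborane reacts through a closed chair (Zimmerman–Traxler) transition state, so the Z geometry gives the syn methyl/hydroxyl pair, and the Ipc groups from (+)-α-pinene direct the crotyl unit to the Si face of the aldehyde, which sets C3 (R) and C4 (R) of 8, the later C4'' and C5''.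

Step 3
Reactants: 8 (3R,4R)-3,7-dimethylocta-1,6-dien-4-ol
Product: 9 tert-butyl{[(3R,4R)-3,7-dimethylocta-1,6-dien-4-yl]oxy}dimethylsilane
Conditions: TBSCl, imidazole, DMF, rt → 40 °C
Reagents that add atoms: tert-butyldimethylsilyl chloride, CC(C)(C)[Si](C)(C)Cl
Why: Standard silylation of a secondary alcohol; the silyl ether keeps the C5'' oxygen apart from the two hydroxyls that are acetylated later.

Step 4
Reactants: 9 tert-butyl{[(3R,4R)-3,7-dimethylocta-1,6-dien-4-yl]oxy}dimethylsilane
Product: 11 (3R,4R)-4-[(tert-butyldimethylsilyl)oxy]-3,7-dimethyloct-6-en-1-ol, via alkyl-9-BBN adduct 10 (not isolated)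
Conditions: 9-BBN, THF, 0 °C → rt; NaOH, H2O2, 0 °C → rt
Reagents that add atoms: 9-BBN, [BH]1[C@H]2CCC[C@@H]1CCC2 (boron unit of 10 only); hydrogen peroxide, OO (hydroxyl oxygen of 11)
Why: Hydroboration–oxidation with the bulky 9-BBN is anti-Markovnikov and selects the monosubstituted alkene over the trisubstituted one; oxidation of the C–B bond does not touch the stereocentres.

Step 5
Reactants: 11 (3R,4R)-4-[(tert-butyldimethylsilyl)oxy]-3,7-dimethyloct-6-en-1-ol
Product: 12 (3R,4R)-4-[(tert-butyldimethylsilyl)oxy]-1-iodo-3,7-dimethyloct-6-ene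
Conditions: PPh3, imidazole, I2, CH2Cl2, 0 °C → rt
Reagents that add atoms: iodine, II
Why: Appel-type (Garegg–Samuelsson) iodination of a primary alcohol by SN2 displacement of the oxyphosphonium ion; the neutral conditions spare the silyl ether and the alkene.

Step 6
Reactants: 12 (3R,4R)-4-[(tert-butyldimethylsilyl)oxy]-1-iodo-3,7-dimethyloct-6-ene; 13 1-(trimethylsilyl)propyne
Product: 16 (6R,7R)-7-[(tert-butyldimethylsilyl)oxy]-6,10-dimethylundec-9-en-1-yne, via lithiated silylpropyne 14 (not isolated), via silylalkyne 15 (not isolated)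
Conditions: 13, n-BuLi, THF, −78 → −20 °C; 12, −78 °C → rt; MeOH, K2CO3, rt
Reagents that add atoms: n-butyllithium, [Li]CCCC (lithium of 14 only)
Why: Deprotonated 1-(trimethylsilyl)propyne is alkylated by primary iodides at the propargylic carbon because the silyl group blocks the allenyl terminus (Corey–Kirst three-carbon homologation), and carbonate-catalysed methanolysis then cleaves only the alkynyl C–Si bond.

Step 7
Reactants: 16 (6R,7R)-7-[(tert-butyldimethylsilyl)oxy]-6,10-dimethylundec-9-en-1-yne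
Product: 19 (2E,7R,8R)-8-[(tert-butyldimethylsilyl)oxy]-3,7,11-trimethyldodeca-2,10-dien-1-ol, via alkenylalane 17 (not isolated), via lithium alanate 18 (not isolated)
Conditions: AlMe3, Cp2ZrCl2 (20 mol%), CH2Cl2, 0 °C → rt; excess AlMe3 evaporated; n-BuLi, THF/hexane, −78 °C; (CH2O)n, −78 °C → rt; aq. Rochelle salt
Reagents that add atoms: trimethylaluminium, C[Al](C)C (C2 methyl of 19; aluminium of 17 and 18); n-butyllithium, [Li]CCCC (butyl and lithium of 18 only); formaldehyde as paraformaldehyde, C=O (the CH2OH carbon and oxygen)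
Why: Negishi zirconium-catalysed carboalumination adds methyl and aluminium syn across the terminal alkyne with methyl on the internal carbon, and the derived alanate is hydroxymethylated by formaldehyde with retention, which gives the E trisubstituted allylic alcohol.

Step 8
Reactants: 19 (2E,7R,8R)-8-[(tert-butyldimethylsilyl)oxy]-3,7,11-trimethyldodeca-2,10-dien-1-ol
Product: 20 [(2R,3R)-3-{(4R,5R)-5-[(tert-butyldimethylsilyl)oxy]-4,8-dimethylnon-7-enyl}-3-methyloxiran-2-yl]methanol
Conditions: Ti(OiPr)4 (10 mol%), D-(−)-diethyl tartrate (12 mol%), t-BuOOH, 4 Å molecular sieves, CH2Cl2, −20 °C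
Reagents that add atoms: tert-butyl hydroperoxide, CC(C)(C)OO
Why: Katsuki–Sharpless asymmetric epoxidation is directed by the allylic hydroxyl, so the remote trisubstituted alkene is untouched, and D-(−)-diethyl tartrate delivers oxygen to the face that gives the (2R,3R)-epoxide, which fixes the future C3 (R) directly and the future C2 through the next step.

Step 9
Reactants: 20 [(2R,3R)-3-{(4R,5R)-5-[(tert-butyldimethylsilyl)oxy]-4,8-dimethylnon-7-enyl}-3-methyloxiran-2-yl]methanol; 21 prop-2-yn-1-ol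
Product: 22 (2R,3S,7R,8R)-8-[(tert-butyldimethylsilyl)oxy]-3,7,11-trimethyl-3-(prop-2-ynyloxy)dodec-10-ene-1,2-diol
Conditions: 21 (10 equiv), BF3·OEt2 (10 mol%), CH2Cl2, −30 → 0 °C
Reagents that add atoms: none
Why: Lewis-acid-catalysed alcoholysis of a trisubstituted epoxide: the alcohol attacks the activated epoxide at the tertiary carbon, where positive charge is best stabilised, from the side opposite the departing oxygen (borderline SN2), which inverts that carbon to C2 (S) and leaves the C3–O bond and its R configuration intact.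

Step 10
Reactants: 22 (2R,3S,7R,8R)-8-[(tert-butyldimethylsilyl)oxy]-3,7,11-trimethyl-3-(prop-2-ynyloxy)dodec-10-ene-1,2-diol
Product: 24 (2R)-2-{(2S,6R,7R)-7-[(tert-butyldimethylsilyl)oxy]-6,10-dimethyl-2-(prop-2-ynyloxy)undec-9-en-2-yl}oxirane, via primary tosylate 23 (not isolated)
Conditions: NaH (2.5 equiv), N-tosylimidazole (1.05 equiv), THF, 0 °C → rt
Reagents that add atoms: N-tosylimidazole, Cc1ccc(cc1)S(=O)(=O)n1ccnc1 (tosyl group of 23 only)
Why: One-pot epoxide synthesis from a 1,2-diol: the primary alkoxide is sulfonylated selectively and the neighbouring C3 alkoxide displaces the tosylate (intramolecular Williamson reaction), so the C3–O bond is kept and C3 stays R.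

Step 11
Reactants: 24 (2R)-2-{(2S,6R,7R)-7-[(tert-butyldimethylsilyl)oxy]-6,10-dimethyl-2-(prop-2-ynyloxy)undec-9-en-2-yl}oxirane; 25 vinylmagnesium bromide
Product: 27 (4R,5S,9R,10R)-10-[(tert-butyldimethylsilyl)oxy]-5,9,13-trimethyl-5-(prop-2-ynyloxy)tetradeca-1,12-dien-4-ol, via magnesium acetylide 26 (not isolated)
Conditions: 25 (4 equiv), CuI (20 mol%), THF, −40 → −10 °C; aq. NH4Cl
Reagents that add atoms: none
Why: Copper-catalysed Grignard opening of a terminal epoxide is an SN2 attack at the unsubstituted carbon C4 and creates the C3 allyl group without touching C3; one equivalent of the Grignard reagent is consumed by the acetylenic C–H, whose bromomagnesium salt is inert and is re-protonated on work-up.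

Step 12
Reactants: 27 (4R,5S,9R,10R)-10-[(tert-butyldimethylsilyl)oxy]-5,9,13-trimethyl-5-(prop-2-ynyloxy)tetradeca-1,12-dien-4-ol
Product: 28 (4R,5S,9R,10R)-10-[(tert-butyldimethylsilyl)oxy]-5,9,13-trimethyl-5-(prop-2-ynyloxy)tetradeca-1,12-dien-4-yl acetate
Conditions: Ac2O, pyridine, DMAP (cat.), CH2Cl2, rt
Reagents that add atoms: acetic anhydride, CC(=O)OC(C)=O
Why: DMAP-catalysed acylation of the hindered secondary C3 hydroxyl installs the acetate the target needs and removes a free hydroxyl before the two metal-catalysed steps.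

Step 13
Reactants: 28 (4R,5S,9R,10R)-10-[(tert-butyldimethylsilyl)oxy]-5,9,13-trimethyl-5-(prop-2-ynyloxy)tetradeca-1,12-dien-4-yl acetate; 29 ethene
Product: 30 (2S,3R)-2-{(4R,5R)-5-[(tert-butyldimethylsilyl)oxy]-4,8-dimethylnon-7-enyl}-6-ethenyl-2-methyl-2,3,4,7-tetrahydrooxepin-3-yl acetate
Conditions: second-generation Grubbs catalyst (H2IMes)(PCy3)Cl2Ru=CHPh (5–10 mol%), ethene (1 atm), CH2Cl2 (5 mM), rt → 40 °C
Reagents that add atoms: none
Why: Ring-closing enyne metathesis under an ethene atmosphere: the ruthenium methylidene exchanges with the allyl terminus to place the alkylidene on C5, this adds across the tethered alkyne with C5–C6 bond formation, and the resulting C1' vinylcarbene is released by ethene as the C1'=C2' vinyl group (ethene–alkyne cross-metathesis followed by ring closure of the resulting butadiene onto the allyl group leads to the same product). The closest known reaction type is the ruthenium-catalysed cycloisomerisation of alkene-tethered propargyl ethers and amines to 1-vinylcycloalkenes with five- to seven-membered rings. The single ring is closed in the exo mode (seven-membered, C5 bonded to the internal alkyne carbon C6); the endo mode would give an eight-membered ring diene and is disfavoured by ring size. No stereocentre is created, and C2, C3, C4'' and C5'' are not touched. The step needs exo over endo closure and reaction at the monosubstituted alkene only: initiation at the unhindered allyl terminus, the fully substituted C2 next to O1 that folds the tether, and the low reactivity of the trisubstituted C7''=C8'' alkene secure this, while high dilution and ethene suppress alkyne oligomerisation.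

Step 14
Reactants: 30 (2S,3R)-2-{(4R,5R)-5-[(tert-butyldimethylsilyl)oxy]-4,8-dimethylnon-7-enyl}-6-ethenyl-2-methyl-2,3,4,7-tetrahydrooxepin-3-yl acetate
Product: 32 (2S,3R,6E)-2-{(4R,5R)-5-[(tert-butyldimethylsilyl)oxy]-4,8-dimethylnon-7-enyl}-6-(2-hydroxyethylidene)-2-methyloxepan-3-yl acetate, via allylboronate 31 (not isolated)
Conditions: Ni(cod)2 (5 mol%), PCy3 (5 mol%), pinacolborane (1.2 equiv), toluene, rt; NaBO3·4H2O, THF/H2O, rt
Reagents that add atoms: pinacolborane, CC1(C)O[BH]OC1(C)C (Bpin of 31 only); sodium perborate, [Na+].[Na+].O[B-]1(O)OO[B-](O)(O)OO1 (hydroxyl oxygen of 32)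
Why: Nickel-catalysed 1,4-hydroboration of a 1,3-diene: zerovalent nickel binds the diene in its s-cis form, hydride goes to the ring terminus C5 and boron to the unsubstituted terminus C2' through an anti π-allyl, so C2' ends cis to C5 across the new C6=C1' bond (6E), and perborate oxidation replaces boron by hydroxyl at the same carbon while sparing the acetate.

Step 15
Reactants: 32 (2S,3R,6E)-2-{(4R,5R)-5-[(tert-butyldimethylsilyl)oxy]-4,8-dimethylnon-7-enyl}-6-(2-hydroxyethylidene)-2-methyloxepan-3-yl acetate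
Product: 33 (2S,3R,6E)-6-(2-acetoxyethylidene)-2-{(4R,5R)-5-[(tert-butyldimethylsilyl)oxy]-4,8-dimethylnon-7-enyl}-2-methyloxepan-3-yl acetate
Conditions: Ac2O, pyridine, DMAP (cat.), CH2Cl2, 0 °C → rt
Reagents that add atoms: acetic anhydride, CC(=O)OC(C)=O
Why: Standard DMAP-catalysed acetylation of the primary allylic alcohol, which would also restore any C3 acetate lost in the oxidative work-up of step 14.

Step 16
Reactants: 33 (2S,3R,6E)-6-(2-acetoxyethylidene)-2-{(4R,5R)-5-[(tert-butyldimethylsilyl)oxy]-4,8-dimethylnon-7-enyl}-2-methyloxepan-3-yl acetate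
Product: 34 (2S,3R,6E)-6-(2-acetoxyethylidene)-2-[(4R,5R)-5-hydroxy-4,8-dimethylnon-7-enyl]-2-methyloxepan-3-yl acetate
Conditions: HF·pyridine, pyridine, THF, 0 °C → rt
Reagents that add atoms: none
Why: Fluoride-mediated cleavage of the Si–O bond of the silyl ether under mildly acidic, non-basic conditions leaves both acetates, the allylic C–O bond and the alkenes alone.

**Compound list**

1 | 4-methylpent-3-en-1-ol | CC(C)=CCCO | starting material
2 | 4-methylpent-3-enal | CC(C)=CCC=O | intermediate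
3 | cis-but-2-ene | C/C=C\C | starting material
4 | (Z)-but-2-enylpotassium | C/C=C\C[K] | intermediate (not isolated)
5 | potassium (Z)-but-2-enyl(methoxy)diisopinocampheylborate | [K+].C/C=C\C[B-](OC)([C@@H]1C[C@@H]2C[C@H]([C@H]1C)C2(C)C)[C@@H]1C[C@@H]2C[C@H]([C@H]1C)C2(C)C | intermediate (not isolated)
6 | (Z)-but-2-enyldiisopinocampheylborane | C/C=C\CB([C@@H]1C[C@@H]2C[C@H]([C@H]1C)C2(C)C)[C@@H]1C[C@@H]2C[C@H]([C@H]1C)C2(C)C | intermediate (not isolated)
7 | (3R,4R)-3,7-dimethylocta-1,6-dien-4-yl diisopinocampheylborinate | C=C[C@@H](C)[C@H](OB([C@@H]1C[C@@H]2C[C@H]([C@H]1C)C2(C)C)[C@@H]1C[C@@H]2C[C@H]([C@H]1C)C2(C)C)CC=C(C)C | intermediate (not isolated)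
8 | (3R,4R)-3,7-dimethylocta-1,6-dien-4-ol (syn) | C=C[C@@H](C)[C@H](O)CC=C(C)C | intermediate
9 | tert-butyl{[(3R,4R)-3,7-dimethylocta-1,6-dien-4-yl]oxy}dimethylsilane | C=C[C@@H](C)[C@H](O[Si](C)(C)C(C)(C)C)CC=C(C)C | intermediate
10 | 9-{(3R,4R)-4-[(tert-butyldimethylsilyl)oxy]-3,7-dimethyloct-6-enyl}-9-borabicyclo[3.3.1]nonane | B1(CC[C@@H](C)[C@H](O[Si](C)(C)C(C)(C)C)CC=C(C)C)[C@H]2CCC[C@@H]1CCC2 | intermediate (not isolated)
11 | (3R,4R)-4-[(tert-butyldimethylsilyl)oxy]-3,7-dimethyloct-6-en-1-ol | OCC[C@@H](C)[C@H](O[Si](C)(C)C(C)(C)C)CC=C(C)C | intermediate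
12 | (3R,4R)-4-[(tert-butyldimethylsilyl)oxy]-1-iodo-3,7-dimethyloct-6-ene | ICC[C@@H](C)[C@H](O[Si](C)(C)C(C)(C)C)CC=C(C)C | intermediate
13 | 1-(trimethylsilyl)propyne | CC#C[Si](C)(C)C | starting material
14 | [3-(trimethylsilyl)prop-2-ynyl]lithium | [Li]CC#C[Si](C)(C)C | intermediate (not isolated)
15 | (6R,7R)-7-[(tert-butyldimethylsilyl)oxy]-6,10-dimethyl-1-(trimethylsilyl)undec-9-en-1-yne | C[Si](C)(C)C#CCCC[C@@H](C)[C@H](O[Si](C)(C)C(C)(C)C)CC=C(C)C | intermediate (not isolated)
16 | (6R,7R)-7-[(tert-butyldimethylsilyl)oxy]-6,10-dimethylundec-9-en-1-yne | C#CCCC[C@@H](C)[C@H](O[Si](C)(C)C(C)(C)C)CC=C(C)C | intermediate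
17 | {(1E,6R,7R)-7-[(tert-butyldimethylsilyl)oxy]-2,6,10-trimethylundeca-1,9-dienyl}dimethylalane | C[Al](C)/C=C(\C)CCC[C@@H](C)[C@H](O[Si](C)(C)C(C)(C)C)CC=C(C)C | intermediate (not isolated)
18 | lithium butyl{(1E,6R,7R)-7-[(tert-butyldimethylsilyl)oxy]-2,6,10-trimethylundeca-1,9-dienyl}dimethylaluminate | [Li+].CCCC[Al-](C)(C)/C=C(\C)CCC[C@@H](C)[C@H](O[Si](C)(C)C(C)(C)C)CC=C(C)C | intermediate (not isolated)
19 | (2E,7R,8R)-8-[(tert-butyldimethylsilyl)oxy]-3,7,11-trimethyldodeca-2,10-dien-1-ol | OC/C=C(\C)CCC[C@@H](C)[C@H](O[Si](C)(C)C(C)(C)C)CC=C(C)C | intermediate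
20 | [(2R,3R)-3-{(4R,5R)-5-[(tert-butyldimethylsilyl)oxy]-4,8-dimethylnon-7-enyl}-3-methyloxiran-2-yl]methanol | OC[C@H]1O[C@]1(C)CCC[C@@H](C)[C@H](O[Si](C)(C)C(C)(C)C)CC=C(C)C | intermediate
21 | prop-2-yn-1-ol | C#CCO | starting material
22 | (2R,3S,7R,8R)-8-[(tert-butyldimethylsilyl)oxy]-3,7,11-trimethyl-3-(prop-2-ynyloxy)dodec-10-ene-1,2-diol | OC[C@@H](O)[C@](C)(CCC[C@@H](C)[C@H](O[Si](C)(C)C(C)(C)C)CC=C(C)C)OCC#C | intermediate
23 | C1 mono-p-toluenesulfonate of diol 22 | Cc1ccc(cc1)S(=O)(=O)OC[C@@H](O)[C@](C)(CCC[C@@H](C)[C@H](O[Si](C)(C)C(C)(C)C)CC=C(C)C)OCC#C | intermediate (not isolated)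
24 | (2R)-2-{(2S,6R,7R)-7-[(tert-butyldimethylsilyl)oxy]-6,10-dimethyl-2-(prop-2-ynyloxy)undec-9-en-2-yl}oxirane | C1O[C@H]1[C@](C)(CCC[C@@H](C)[C@H](O[Si](C)(C)C(C)(C)C)CC=C(C)C)OCC#C | intermediate
25 | vinylmagnesium bromide | C=C[Mg]Br | starting material
26 | bromomagnesium acetylide of epoxide 24 | C1O[C@H]1[C@](C)(CCC[C@@H](C)[C@H](O[Si](C)(C)C(C)(C)C)CC=C(C)C)OCC#C[Mg]Br | intermediate (not isolated)
27 | (4R,5S,9R,10R)-10-[(tert-butyldimethylsilyl)oxy]-5,9,13-trimethyl-5-(prop-2-ynyloxy)tetradeca-1,12-dien-4-ol | C=CC[C@@H](O)[C@](C)(CCC[C@@H](C)[C@H](O[Si](C)(C)C(C)(C)C)CC=C(C)C)OCC#C | intermediate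
28 | (4R,5S,9R,10R)-10-[(tert-butyldimethylsilyl)oxy]-5,9,13-trimethyl-5-(prop-2-ynyloxy)tetradeca-1,12-dien-4-yl acetate (metathesis precursor) | C=CC[C@@H](OC(C)=O)[C@](C)(CCC[C@@H](C)[C@H](O[Si](C)(C)C(C)(C)C)CC=C(C)C)OCC#C | intermediate
29 | ethene | C=C | starting material
30 | (2S,3R)-2-{(4R,5R)-5-[(tert-butyldimethylsilyl)oxy]-4,8-dimethylnon-7-enyl}-6-ethenyl-2-methyl-2,3,4,7-tetrahydrooxepin-3-yl acetate | C=CC1=CC[C@@H](OC(C)=O)[C@](C)(CCC[C@@H](C)[C@H](O[Si](C)(C)C(C)(C)C)CC=C(C)C)OC1 | intermediate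
31 | (2S,3R,6E)-2-{(4R,5R)-5-[(tert-butyldimethylsilyl)oxy]-4,8-dimethylnon-7-enyl}-2-methyl-6-[2-(pinacolboryl)ethylidene]oxepan-3-yl acetate | CC1(C)OB(C/C=C2\CC[C@@H](OC(C)=O)[C@](C)(CCC[C@@H](C)[C@H](O[Si](C)(C)C(C)(C)C)CC=C(C)C)OC2)OC1(C)C | intermediate (not isolated)
32 | (2S,3R,6E)-2-{(4R,5R)-5-[(tert-butyldimethylsilyl)oxy]-4,8-dimethylnon-7-enyl}-6-(2-hydroxyethylidene)-2-methyloxepan-3-yl acetate | OC/C=C1\CC[C@@H](OC(C)=O)[C@](C)(CCC[C@@H](C)[C@H](O[Si](C)(C)C(C)(C)C)CC=C(C)C)OC1 | intermediate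
33 | (2S,3R,6E)-6-(2-acetoxyethylidene)-2-{(4R,5R)-5-[(tert-butyldimethylsilyl)oxy]-4,8-dimethylnon-7-enyl}-2-methyloxepan-3-yl acetate | CC(=O)OC/C=C1\CC[C@@H](OC(C)=O)[C@](C)(CCC[C@@H](C)[C@H](O[Si](C)(C)C(C)(C)C)CC=C(C)C)OC1 | intermediate
34 | (2S,3R,6E)-6-(2-acetoxyethylidene)-2-[(4R,5R)-5-hydroxy-4,8-dimethylnon-7-enyl]-2-methyloxepan-3-yl acetate (CNP0194639.1) | CC(=O)OC/C=C1\CC[C@@H](OC(C)=O)[C@](C)(CCC[C@@H](C)[C@H](O)CC=C(C)C)OC1 | target

**Summary**

Total step count: 16. Longest linear sequence: 16 steps (1 → 34); compounds 3, 13, 21, 25 and 29 enter as purchased.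

**Steps most likely to fail**

1. Step 13 (ring-closing enyne metathesis). Cross-metathesis of the alkyne with ethene and alkyne oligomerisation may outrun ring closure, or the alkylidene may be held by the ether and acetate oxygens, so that the seven-membered ring does not close. The fallback sets out from 28 and comes back at 30: the alkyne is first turned into the diene by non-metathesis chemistry and the ring is then closed by ordinary alkene metathesis. Mo(CO)3(CNtBu)3-catalysed hydrostannation of 28 with Bu3SnH, which places tin on the internal alkyne carbon of propargylic ethers, should give the 2-(tributylstannyl)allyl ether F1. Stille coupling with vinyl bromide (Pd(PPh3)4, CuI, DMF) should give the 2-methylidenebut-3-enyl ether F2. Ring-closing metathesis of the allyl terminus onto the 1,1-disubstituted alkene of F2 with the second-generation Hoveyda–Grubbs catalyst (H2IMes)Cl2Ru=CH(C6H4-2-OiPr) then delivers 30.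

2. Step 14 (1,4-hydroboration and oxidation). Hydride and boron may be delivered to one double bond only or with reversed regiochemistry, or a 1,3-boron shift in the allylboronate may erode the alkene geometry before oxidation. The fallback sets out from 30 and comes back at 32 and uses iron-catalysed 1,4-hydrosilylation in place of hydroboration. Triethoxysilane with an (iminopyridine)FeCl2 precatalyst reduced by magnesium adds hydrogen to C5 and silicon to C2' of the s-cis diene and should give the configurationally stable allyl(triethoxy)silane F3. Tamao–Fleming oxidation (H2O2, KF, KHCO3, THF/MeOH) converts C–Si into C–OH with retention and gives 32; any acetate loss is made good in step 15.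

3. Step 9 (epoxide alcoholysis at the tertiary carbon). Ionisation of the tertiary C–O bond may outrun capture by the weakly nucleophilic alcohol, leading to 1,2-hydride shift (Meinwald rearrangement) or to partial loss of inversion at C2. The fallback sets out from 20 and comes back at 22: oxygen is put on C2 by water and the propargyl group is attached afterwards by O-alkylation. Acid-catalysed hydrolysis (cat. HClO4, THF/H2O, 0 °C) opens 20 at the tertiary carbon with inversion to the 1,2,3-triol F4. 2,2-Dimethoxypropane with PPTS ties the C3 and C4 hydroxyls into the terminal acetonide F5. KH and propargyl bromide (Williamson ether synthesis, Bu4NI cat., THF) alkylate the free tertiary hydroxyl to the propargyl ether F6. Aqueous acetic acid removes the acetonide and returns 22.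

**Further compounds**

F1 | step 13 | (4R,5S,9R,10R)-10-[(tert-butyldimethylsilyl)oxy]-5,9,13-trimethyl-5-{[2-(tributylstannyl)prop-2-enyl]oxy}tetradeca-1,12-dien-4-yl acetate | C=CC[C@@H](OC(C)=O)[C@](C)(CCC[C@@H](C)[C@H](O[Si](C)(C)C(C)(C)C)CC=C(C)C)OCC(=C)[Sn](CCCC)(CCCC)CCCC
F2 | step 13 | (4R,5S,9R,10R)-10-[(tert-butyldimethylsilyl)oxy]-5,9,13-trimethyl-5-[(2-methylidenebut-3-enyl)oxy]tetradeca-1,12-dien-4-yl acetate | C=CC[C@@H](OC(C)=O)[C@](C)(CCC[C@@H](C)[C@H](O[Si](C)(C)C(C)(C)C)CC=C(C)C)OCC(=C)C=C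
F3 | step 14 | (2S,3R,6E)-2-{(4R,5R)-5-[(tert-butyldimethylsilyl)oxy]-4,8-dimethylnon-7-enyl}-2-methyl-6-[2-(triethoxysilyl)ethylidene]oxepan-3-yl acetate | CCO[Si](OCC)(OCC)C/C=C1\CC[C@@H](OC(C)=O)[C@](C)(CCC[C@@H](C)[C@H](O[Si](C)(C)C(C)(C)C)CC=C(C)C)OC1
F4 | step 9 | (2R,3S,7R,8R)-8-[(tert-butyldimethylsilyl)oxy]-3,7,11-trimethyldodec-10-ene-1,2,3-triol | OC[C@@H](O)[C@](C)(CCC[C@@H](C)[C@H](O[Si](C)(C)C(C)(C)C)CC=C(C)C)O
F5 | step 9 | (2S,6R,7R)-7-[(tert-butyldimethylsilyl)oxy]-2-[(4R)-2,2-dimethyl-1,3-dioxolan-4-yl]-6,10-dimethylundec-9-en-2-ol | C1OC(C)(C)O[C@H]1[C@](C)(CCC[C@@H](C)[C@H](O[Si](C)(C)C(C)(C)C)CC=C(C)C)O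
F6 | step 9 | (4R)-4-{(2S,6R,7R)-7-[(tert-butyldimethylsilyl)oxy]-6,10-dimethyl-2-(prop-2-ynyloxy)undec-9-en-2-yl}-2,2-dimethyl-1,3-dioxolane | C1OC(C)(C)O[C@H]1[C@](C)(CCC[C@@H](C)[C@H](O[Si](C)(C)C(C)(C)C)CC=C(C)C)OCC#C
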